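**Plan**
1. Numbering follows indene: C1–C3 are the ring CH2 groups, C3a/C7a the ring fusion, C4=C5 the ring alkene; C6 carries the acid arm C1''–C8'' and C7 the dienoate arm C1'–C5'.
2. The retrosynthesis cuts C1'=C2' (HWE), then C1–C2 and C2–C3 (bis-sulfone cycloalkylation), then C2''–C3'' (Suzuki) and C1''=C2'' (iodo-olefination), which leaves a cyclohexene with four one-carbon arms.
3. The enabling feature: C3 (on C3a) and C1'' (on C6) are cis across the C4=C5 alkene and anti to the cis pair C1' (on C7)/C1 (on C7a). Tied together as a C3–C1'' glycol they are the third bridge of a bicyclo[2.2.2]octene, which a Diels–Alder cut at C3a–C3 and C6–C1'' divides into cis-1,2-dihydrophthalic anhydride and vinylene carbonate.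
4. Forward: phthalic acid supplies the six-membered ring; the cycloaddition closes the temporary bridge ring; methanolysis tells C1 from C1'; periodate reopens the bridge and a lactol tells C3 from C1''; the acid arm is attached, the five-membered ring is closed, and the dienoate arm comes last.
5. Stereochemistry: the relative configuration of C3a, C6, C7 and C7a comes from cycloaddition anti to the anhydride, the absolute configuration from the quinine-mediated opening of the meso anhydride, and the four E alkenes from Takai, Suzuki and HWE reactions.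

Key step: step 3

Remark 1: quinine is assumed to open 5 in the sense usual for endo-bicyclic meso anhydrides (methanol at the carbonyl that becomes C1); if the sense is the opposite, quinidine takes its place and nothing else changes.
Remark 2: 5 is drawn with the carbonate on the alkene side (endo); an exo-carbonate isomer would differ only at C3/C1'' and would merge with the route at 12.

Step 1
Reactants: 1 phthalic acid
Product: 2 (±)-trans-1,2-dihydrophthalic acid
Conditions: 3% Na/Hg, NaOAc, aq. AcOH, 0–10 °C
Reagents that add atoms: none
Why: Dissolving-metal reduction of the arene dicarboxylate (electron transfer, then protonation at the two carboxyl-bearing carbons) stops at the 1,2-dihydro stage under acetate buffering and should give the racemic trans diacid, a long-established preparation.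

Step 2
Reactants: 2 (±)-trans-1,2-dihydrophthalic acid
Product: 3 cis-1,2-dihydrophthalic anhydride (meso)
Conditions: Ac2O, 100 °C, short heating
Reagents that add atoms: none
Why: Cyclodehydration through the mixed acetic anhydride, in which the α-carbonyl, allylic hydrogen epimerises and only the cis diacid can close to the five-membered anhydride, so the meso cis-anhydride should result; heating is kept short to avoid drift of the diene.

Step 3
Reactants: 3 cis-1,2-dihydrophthalic anhydride; 4 vinylene carbonate
Product: 5 meso anti adduct (bicyclo[2.2.2]octene with the anhydride on C7/C7a and the cyclic carbonate on C3/C1'')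
Conditions: neat 4 (5 equiv), BHT (cat.), sealed tube, 140–150 °C
Reagents that add atoms: none
Why: This is a concerted thermal [4π+2π] cycloaddition, suprafacial on both partners, of the ring diene C3a=C4–C5=C6 with the cis alkene of vinylene carbonate; the closest known reaction type is the Diels–Alder reaction of cyclohexa-1,3-dienes, including cis-5,6-disubstituted ones, with vinylene carbonate. The ring that closes is the six-membered bridge ring C3a–C3–C1''–C6–C5–C4, closed by intermolecular [4+2] addition across C3a and C6, which creates the bicyclo[2.2.2]octene while the cyclohexene of the target is the diene's own ring. C3a and C6 are set by the diene face that is attacked: the cis-fused anhydride on the sp3 carbons C7/C7a shields its own face, so both new bonds form anti to C1' and C1, and C7/C7a keep the cis relationship they have in 3. C3 and C1'' are set by the cis geometry of the dienophile and by its endo or exo orientation, which is of no consequence because both centres become sp2 in step 8. The selectivity the step needs is facial (anti) and is secured by the anhydride; the adduct is meso, so no absolute configuration is at stake yet. Excess neat dienophile and a radical inhibitor offset the low dienophilicity, and the temperature is held as low as conversion allows to limit hydrogen shifts in 3.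

Step 4
Reactants: 5 meso anti adduct
Product: 6 hemiester (C1 methyl ester on C7a; C1' carboxylic acid on C7; carbonate intact)
Conditions: quinine (1.1 equiv), MeOH (3 equiv), toluene/CCl4, −55 °C; then dil. HCl
Reagents that add atoms: methanol, CO
Why: Alkaloid-mediated enantioselective alcoholysis of a meso anhydride, in which quinine directs methanol to one of the two enantiotopic carbonyls (the one that becomes C1) and thereby fixes the absolute configuration of C3a, C6, C7 and C7a at once, while the less electrophilic cyclic carbonate is not attacked at this temperature.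

Step 5
Reactants: 6 hemiester
Product: 8 hydroxy ester (C1' carbinol; C1 methyl ester), via mixed carbonic anhydride 7 (not isolated)
Conditions: i-BuOCOCl, N-methylmorpholine, THF, −15 °C; then NaBH4, MeOH, −15 → 0 °C; neutral work-up
Reagents that add atoms: none
Why: Activation of the acid as the mixed carbonic anhydride followed by borohydride reduction converts only the carboxylic acid into the primary alcohol and leaves methyl ester, cyclic carbonate and alkene untouched; the product is kept cold and neutral and silylated at once so that it does not lactonise onto the C1 ester.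

Step 6
Reactants: 8 hydroxy ester
Product: 9 silyl ether (C1'–OTBDPS; C1 methyl ester; carbonate)
Conditions: TBDPSCl, imidazole, DMF, 0 °C → rt
Reagents that add atoms: tert-butyl(chloro)diphenylsilane, CC(C)(C)[Si](Cl)(c1ccccc1)c1ccccc1
Why: Imidazole-promoted silylation of a primary alcohol, which marks C1' with a robust ether that lasts until step 17 and rules out lactonisation.

Step 7
Reactants: 9 silyl ether
Product: 10 triol (C1 carbinol; cis-diol on C3/C1''; C1'–OTBDPS)
Conditions: LiAlH4, THF, 0 °C
Reagents that add atoms: none
Why: Hydride reduction, in which LiAlH4 reduces the methyl ester to the C1 carbinol and the cyclic carbonate to the cis-diol in one operation, while the silyl ether and the isolated alkene are inert at 0 °C.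

Step 8
Reactants: 10 triol
Product: 12 lactol aldehyde (trans-fused C1–O–C3 lactol as anomers; free C1'' aldehyde on C6), via hydroxy dialdehyde 11 (not isolated)
Conditions: NaIO4, THF/pH 7 buffer, 0 °C; used crude
Reagents that add atoms: none
Why: Malaprade glycol cleavage of the rigid cis-diol cuts C3–C1'' and turns the bridge into two aldehydes, of which only C3 has the C1 hydroxyl within reach (trans-1,2 on the ring) and closes to the five-membered lactol, which tells C3 from C1''; no bond to C3a or C6 is broken and the neutral, cold medium guards these allylic α-centres.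

Step 9
Reactants: 12 lactol aldehyde
Product: 13 (E)-vinyl iodide lactol
Conditions: CrCl2 (6 equiv), CHI3 (2 equiv), THF, 0 °C → rt, dark
Reagents that add atoms: iodoform, IC(I)I
Why: Takai iodo-olefination, in which the gem-dichromium species from CHI3/CrCl2 adds to the free C1'' aldehyde and eliminates to the (E)-vinyl iodide under essentially neutral conditions, so that C6 should keep its configuration and the masked C3 lactol should react much more slowly than the free aldehyde.

Step 10
Reactants: 13 (E)-vinyl iodide lactol
Product: 14 vinyl iodide diol (C1 and C3 carbinols)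
Conditions: NaBH4, MeOH, 0 °C
Reagents that add atoms: none
Why: Borohydride reduces the lactol through its open hydroxy-aldehyde form to the primary alcohol and so gives the 1,4-diol, with vinyl iodide and silyl ether inert.

Step 11
Reactants: 15 hex-5-ynoic acid
Product: 16 tert-butyl hex-5-ynoate
Conditions: tert-butyl 2,2,2-trichloroacetimidate, BF3·OEt2 (cat.), CH2Cl2/cyclohexane, rt
Reagents that add atoms: tert-butyl 2,2,2-trichloroacetimidate, CC(C)(C)OC(=N)C(Cl)(Cl)Cl
Why: Acid-catalysed tert-butylation of a carboxylic acid by the imidate gives an ester that should survive hydride, carbanion and amalgam steps and can be removed at the end without touching a methyl ester.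

Step 12
Reactants: 16 tert-butyl hex-5-ynoate
Product: 17 tert-butyl (E)-6-(pinacolboryl)hex-5-enoate
Conditions: pinacolborane, Cp2Zr(H)Cl (5 mol%), Et3N (5 mol%), neat, 60 °C
Reagents that add atoms: pinacolborane, CC1(C)OBOC1(C)C
Why: Zirconocene-hydride-catalysed hydroboration of a terminal alkyne is a syn, anti-Markovnikov addition and should give the (E)-alkenylboronate with the ester untouched.

Step 13
Reactants: 14 vinyl iodide diol; 17 tert-butyl (E)-6-(pinacolboryl)hex-5-enoate
Product: 18 diene diol (C6 arm complete as (1''E,3''E)-diene tert-butyl ester)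
Conditions: Pd(dppf)Cl2 (5 mol%), K3PO4, THF/H2O, rt, degassed
Reagents that add atoms: none
Why: Suzuki–Miyaura coupling of an (E)-alkenyl iodide with an (E)-alkenylboronate proceeds with retention at both sp2 carbons and forms C2''–C3'' as the E,E-diene, the free hydroxyls and the ester being tolerated by the mild aqueous base.

Step 14
Reactants: 18 diene diol
Product: 19 dimesylate
Conditions: MsCl (3 equiv), Et3N, CH2Cl2, −10 °C
Reagents that add atoms: methanesulfonyl chloride, CS(=O)(=O)Cl
Why: Sulfonylation of both primary alcohols at low temperature with excess reagent, fast enough to outrun cyclisation of a monomesylate to the tetrahydrofuran.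

Step 15
Reactants: 19 dimesylate; 20 bis(phenylsulfonyl)methane
Product: 22 bis-sulfone (trans-fused hydrindene with C2 bearing two phenylsulfonyl groups), via monoalkylated mesylate 21 (not isolated)
Conditions: Cs2CO3, Bu4NI (10 mol%), DMF, 70 °C
Reagents that add atoms: none
Why: Double alkylation of the doubly stabilised, weakly basic bis-sulfonyl carbanion, first by intermolecular SN2 at one primary mesylate (drawn at C3, the order being immaterial) and then by 5-exo-tet closure at the other, forms C1–C2 and C2–C3 and with them the five-membered ring, whose trans fusion is already fixed at C3a/C7a.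

Step 16
Reactants: 22 bis-sulfone
Product: 24 hydrindene silyl ether (C2 = CH2), via monosulfone 23 (not isolated)
Conditions: 6% Na/Hg, Na2HPO4, MeOH/THF, −20 °C → rt
Reagents that add atoms: none
Why: Reductive desulfonylation by electron transfer from the amalgam in buffered methanol removes the two sulfonyl groups one after the other and leaves C2 as CH2, while the ring alkene, the non-activated 1,3-diene (as in Julia olefinations that deliver dienes), the tert-butyl ester and the silyl ether should not be reduced.

Step 17
Reactants: 24 hydrindene silyl ether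
Product: 25 primary alcohol (C1'–OH)
Conditions: TBAF, THF, 0 °C → rt
Reagents that add atoms: none
Why: Fluoride-induced desilylation frees the C1' alcohol, the tert-butyl ester and the diene being inert.

Step 18
Reactants: 25 primary alcohol
Product: 26 aldehyde (C1' = CHO on C7)
Conditions: Dess–Martin periodinane, NaHCO3, CH2Cl2, 0 °C; used crude
Reagents that add atoms: none
Why: Dess–Martin oxidation under bicarbonate buffer gives the aldehyde without acid or strong base, so that C7, now α to a carbonyl, should keep its configuration.

Step 19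
Reactants: 26 aldehyde; 27 trimethyl 4-phosphonocrotonate
Product: 28 diester (methyl (2'E,4'E)-dienoate on C7; tert-butyl ester on the C6 arm)
Conditions: 27 (1.5 equiv), LiHMDS, THF, −78 → 0 °C
Reagents that add atoms: none
Why: Vinylogous Horner–Wadsworth–Emmons reaction, in which the lithiated phosphonocrotonate adds through its α-carbon to the aldehyde and loses phosphate to form C1'=C2' trans, giving the E,E-dienoate, while the low temperature and the weakly basic anion protect C7.

Step 20
Reactants: 28 diester
Product: 30 aplidic acid A, via trimethylsilyl ester 29 (not isolated)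
Conditions: TMSOTf, 2,6-lutidine, CH2Cl2, 0 °C; then aq. pH 5 buffer
Reagents that add atoms: none
Why: Silyl triflate with a hindered base converts the tert-butyl ester into the silyl ester with loss of isobutene and without free Brønsted acid, which should spare both dienes and the methyl ester, and the aqueous work-up hydrolyses the silyl ester to the acid.

**Compound list**
1 | phthalic acid | OC(=O)c1ccccc1C(=O)O | starting material
2 | (±)-trans-1,2-dihydrophthalic acid (trans-cyclohexa-3,5-diene-1,2-dicarboxylic acid; one enantiomer drawn) | OC(=O)[C@H]1C=CC=C[C@@H]1C(=O)O | intermediate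
3 | cis-1,2-dihydrophthalic anhydride (cis-cyclohexa-3,5-diene-1,2-dicarboxylic anhydride, meso) | O=C1OC(=O)[C@H]2C=CC=C[C@@H]12 | intermediate
4 | vinylene carbonate | O=C1OC=CO1 | starting material
5 | meso anti adduct: 7,8-(carbonyldioxy)bicyclo[2.2.2]oct-5-ene-2,3-dicarboxylic anhydride, anhydride and carbonate both on the alkene side | O=C1OC(=O)[C@H]2[C@@H]1[C@H]3C=C[C@@H]2[C@@H]4OC(=O)O[C@H]34 | intermediate
6 | hemiester of 5: methyl ester at C1 (on C7a), free acid at C1' (on C7) | COC(=O)[C@H]1[C@@H](C(=O)O)[C@H]2C=C[C@@H]1[C@@H]3OC(=O)O[C@H]23 | intermediate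
7 | mixed isobutyl carbonic anhydride of 6 at C1' | COC(=O)[C@H]1[C@@H](C(=O)OC(=O)OCC(C)C)[C@H]2C=C[C@@H]1[C@@H]3OC(=O)O[C@H]23 | intermediate (not isolated)
8 | hydroxy ester: C1' = CH2OH, C1 = CO2Me, carbonate intact | COC(=O)[C@H]1[C@@H](CO)[C@H]2C=C[C@@H]1[C@@H]3OC(=O)O[C@H]23 | intermediate
9 | silyl ether: C1'–OTBDPS, C1 = CO2Me, carbonate intact | COC(=O)[C@H]1[C@@H](CO[Si](c4ccccc4)(c4ccccc4)C(C)(C)C)[C@H]2C=C[C@@H]1[C@@H]3OC(=O)O[C@H]23 | intermediate
10 | triol: C1 = CH2OH, cis-diol on the C3–C1'' bridge, C1'–OTBDPS | OC[C@H]1[C@@H](CO[Si](c3ccccc3)(c3ccccc3)C(C)(C)C)[C@H]2C=C[C@@H]1[C@H](O)[C@@H]2O | intermediate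
11 | hydroxy dialdehyde: cyclohexene with CHO (C3) on C3a, CHO (C1'') on C6, CH2OH (C1) on C7a, CH2OTBDPS (C1') on C7 | O=C[C@@H]1C=C[C@H](C=O)[C@@H](CO)[C@H]1CO[Si](c2ccccc2)(c2ccccc2)C(C)(C)C | intermediate (not isolated)
12 | lactol aldehyde: trans-fused lactol C1–O–C3(OH) (anomers), CHO on C6, CH2OTBDPS on C7 | O=C[C@@H]1C=C[C@@H]2C(O)OC[C@H]2[C@H]1CO[Si](c3ccccc3)(c3ccccc3)C(C)(C)C | intermediate
13 | (E)-vinyl iodide lactol: C6–CH=CHI, lactol as in 12 | I/C=C/[C@@H]1C=C[C@@H]2C(O)OC[C@H]2[C@H]1CO[Si](c3ccccc3)(c3ccccc3)C(C)(C)C | intermediate
14 | vinyl iodide diol: CH2OH on C3a and on C7a (trans), (E)-CH=CHI on C6, CH2OTBDPS on C7 | I/C=C/[C@@H]1C=C[C@H](CO)[C@@H](CO)[C@H]1CO[Si](c2ccccc2)(c2ccccc2)C(C)(C)C | intermediate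
15 | hex-5-ynoic acid | C#CCCCC(=O)O | starting material
16 | tert-butyl hex-5-ynoate | C#CCCCC(=O)OC(C)(C)C | intermediate
17 | tert-butyl (E)-6-(4,4,5,5-tetramethyl-1,3,2-dioxaborolan-2-yl)hex-5-enoate | CC(C)(C)OC(=O)CCC/C=C/B1OC(C)(C)C(C)(C)O1 | intermediate
18 | diene diol: C6 arm = (1''E,3''E)-diene ending in CO2tBu; CH2OH on C3a and C7a; CH2OTBDPS on C7 | CC(C)(C)OC(=O)CCC/C=C/C=C/[C@@H]1C=C[C@H](CO)[C@@H](CO)[C@H]1CO[Si](c2ccccc2)(c2ccccc2)C(C)(C)C | intermediate
19 | dimesylate of 18 | CC(C)(C)OC(=O)CCC/C=C/C=C/[C@@H]1C=C[C@H](COS(C)(=O)=O)[C@@H](COS(C)(=O)=O)[C@H]1CO[Si](c2ccccc2)(c2ccccc2)C(C)(C)C | intermediate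
20 | bis(phenylsulfonyl)methane | O=S(=O)(CS(=O)(=O)c1ccccc1)c1ccccc1 | starting material
21 | monoalkylated mesylate: C3–CH(SO2Ph)2 on C3a, C1–OMs on C7a (regiochemistry of the first alkylation immaterial) | CC(C)(C)OC(=O)CCC/C=C/C=C/[C@@H]1C=C[C@H](CC(S(=O)(=O)c2ccccc2)S(=O)(=O)c2ccccc2)[C@@H](COS(C)(=O)=O)[C@H]1CO[Si](c2ccccc2)(c2ccccc2)C(C)(C)C | intermediate (not isolated)
22 | bis-sulfone: trans-fused 2,2-bis(phenylsulfonyl)hydrindene with both side chains | CC(C)(C)OC(=O)CCC/C=C/C=C/[C@@H]1C=C[C@@H]2CC(S(=O)(=O)c3ccccc3)(S(=O)(=O)c3ccccc3)C[C@H]2[C@H]1CO[Si](c3ccccc3)(c3ccccc3)C(C)(C)C | intermediate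
23 | monosulfone: 2-(phenylsulfonyl)hydrindene (C2 epimers) | CC(C)(C)OC(=O)CCC/C=C/C=C/[C@@H]1C=C[C@@H]2CC(S(=O)(=O)c3ccccc3)C[C@H]2[C@H]1CO[Si](c3ccccc3)(c3ccccc3)C(C)(C)C | intermediate (not isolated)
24 | hydrindene silyl ether: trans-fused ring complete, C1'–OTBDPS on C7, diene tert-butyl ester arm on C6 | CC(C)(C)OC(=O)CCC/C=C/C=C/[C@@H]1C=C[C@@H]2CCC[C@H]2[C@H]1CO[Si](c3ccccc3)(c3ccccc3)C(C)(C)C | intermediate
25 | primary alcohol: C1'–OH on C7 | CC(C)(C)OC(=O)CCC/C=C/C=C/[C@@H]1C=C[C@@H]2CCC[C@H]2[C@H]1CO | intermediate
26 | aldehyde: C1' = CHO on C7 | CC(C)(C)OC(=O)CCC/C=C/C=C/[C@@H]1C=C[C@@H]2CCC[C@H]2[C@H]1C=O | intermediate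
27 | trimethyl 4-phosphonocrotonate (methyl (E)-4-(dimethoxyphosphoryl)but-2-enoate) | COC(=O)/C=C/CP(=O)(OC)OC | starting material
28 | diester: methyl (2'E,4'E)-dienoate on C7, tert-butyl ester at the end of the C6 arm | CC(C)(C)OC(=O)CCC/C=C/C=C/[C@@H]1C=C[C@@H]2CCC[C@H]2[C@H]1/C=C/C=C/C(=O)OC | intermediate
29 | trimethylsilyl ester of aplidic acid A | C[Si](C)(C)OC(=O)CCC/C=C/C=C/[C@@H]1C=C[C@@H]2CCC[C@H]2[C@H]1/C=C/C=C/C(=O)OC | intermediate (not isolated)
30 | aplidic acid A | COC(=O)/C=C/C=C/[C@@H]1[C@@H]2CCC[C@H]2C=C[C@H]1/C=C/C=C/CCCC(=O)O | target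

**Step count**
Total: 20 steps. Longest linear sequence: 18 steps (steps 1–10 and 13–20, from phthalic acid); steps 11–12 form the side branch to boronate 17.

**Steps most likely to fail**

Step 3. Hydrogen shifts, aromatisation or dimerisation of diene 3 may outpace the slow cycloaddition to the weakly dienophilic vinylene carbonate. The fallback exchanges the roles of the partners and sets out from vinylene carbonate 4. Heated with buta-1,3-diene in a sealed tube, a robust diene for this dienophile, it should give cis-cyclohex-4-ene-1,2-diyl carbonate F1. Bromine addition gives the trans-dibromide F2, and double dehydrobromination (LiCl, Li2CO3, DMF, heat, as practised on the corresponding diacetate) gives the cis-5,6-(carbonyldioxy)cyclohexa-1,3-diene F3. This diene should add maleic anhydride at room temperature, anti to the carbonate and endo, to give the same meso adduct 5, where the route is rejoined.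

Step 9. The free C1'' aldehyde must be olefinated beside the C3 lactol, and its α-carbon C6 is allylic. Olefination of the ring-opened lactol, epimerisation at C6 or migration of C4=C5 into conjugation may therefore compete. The fallback differentiates C3 and C1'' by lactonisation instead and sets out from silyl ether 9.
- K2CO3 in methanol removes only the carbonate and gives the diol ester F4.
- Periodate cleavage gives the dialdehyde ester F5, which is reduced in the same flask by NaBH4 to the diol ester F6.
- Acid catalysis (CSA) then closes the C3 hydroxyl onto the C1 ester to the trans-fused hydroxy lactone F7; the C1'' hydroxyl cannot reach the ester.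
- Buffered Dess–Martin oxidation gives the aldehyde lactone F8, which now holds a single aldehyde-level carbon.
- Takai olefination gives the vinyl iodide lactone F9, and LiBH4 reduces the lactone to diol 14, where the route is rejoined.

Step 15. The bulky bis-sulfonyl carbanion may displace the β-branched mesylates too slowly, so that E2 elimination toward an exocyclic diene or ether formation takes over. The fallback uses a small, more nucleophilic mono-sulfonyl carbanion and closes the ring by intramolecular alkylation; it sets out from dimesylate 19. Lithiated methyl phenyl sulfone (2.5 equiv, THF/DMPU, −78 → 0 °C) displaces one mesylate to give the sulfone mesylate F10 (drawn alkylated at C3; the C1 isomer converges). Excess reagent deprotonates F10 next to sulfur, and 5-exo-tet closure gives monosulfone 23, here isolated. The route is rejoined at 23, which the amalgam conditions of step 16 reduce to 24.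

**Further compounds**
F1 | step 3 | cis-cyclohex-4-ene-1,2-diyl carbonate | O=C1O[C@H]2CC=CC[C@H]2O1
F2 | step 3 | trans-4,5-dibromocyclohexane-cis-1,2-diyl carbonate (racemic) | O=C1O[C@H]2C[C@H](Br)[C@@H](Br)C[C@H]2O1
F3 | step 3 | cis-cyclohexa-3,5-diene-1,2-diyl carbonate | O=C1O[C@H]2C=CC=C[C@H]2O1
F4 | step 9 | diol ester (9 without the carbonate) | COC(=O)[C@H]1[C@@H](CO[Si](c3ccccc3)(c3ccccc3)C(C)(C)C)[C@H]2C=C[C@@H]1[C@H](O)[C@@H]2O
F5 | step 9 | dialdehyde ester | O=C[C@@H]1C=C[C@H](C=O)[C@@H](C(=O)OC)[C@H]1CO[Si](c2ccccc2)(c2ccccc2)C(C)(C)C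
F6 | step 9 | diol ester (C3 and C1'' carbinols) | OC[C@@H]1C=C[C@H](CO)[C@@H](C(=O)OC)[C@H]1CO[Si](c2ccccc2)(c2ccccc2)C(C)(C)C
F7 | step 9 | trans-fused hydroxy lactone (C1(=O)–O–C3; free C1''–OH) | OC[C@@H]1C=C[C@@H]2COC(=O)[C@H]2[C@H]1CO[Si](c3ccccc3)(c3ccccc3)C(C)(C)C
F8 | step 9 | aldehyde lactone | O=C[C@@H]1C=C[C@@H]2COC(=O)[C@H]2[C@H]1CO[Si](c3ccccc3)(c3ccccc3)C(C)(C)C
F9 | step 9 | (E)-vinyl iodide lactone | I/C=C/[C@@H]1C=C[C@@H]2COC(=O)[C@H]2[C@H]1CO[Si](c3ccccc3)(c3ccccc3)C(C)(C)C
F10 | step 15 | sulfone mesylate (C3–CH2SO2Ph on C3a; C1–OMs on C7a) | CC(C)(C)OC(=O)CCC/C=C/C=C/[C@@H]1C=C[C@H](CCS(=O)(=O)c2ccccc2)[C@@H](COS(C)(=O)=O)[C@H]1CO[Si](c2ccccc2)(c2ccccc2)C(C)(C)C
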